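The route rests on cutting the bond between the exocyclic alkene CH on C5 of the butenolide (tetronate) ring and the neighbouring CH(CH3) carbon, the only stereocentre. Because this E-configured C5=CH unit carries the stereocentre directly, an alkenylpalladium of fixed geometry can add to (E)-but-2-en-1-ol. One enantioselective redox-relay Heck reaction then forms the C–C bond, sets the S centre, preserves the contra-thermodynamic E alkene and leaves an aldehyde handle. Its precursor is a MOM-protected (E)-5-(iodomethylidene)tetronate, closed beforehand by anti iodolactonisation of a terminal enynoic acid. The furanoterpenoid chain follows by alkylzinc–allyl chloride coupling, and the stearate comes last.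

Key step: step 6

Assumption: with the alkene bound next to the oxazoline and its hydroxymethyl-bearing carbon turned away from the tert-butyl group, the (S)-configured pyridine-oxazoline ligand is expected to give the S aldehyde from the E alkenol. The configuration is to be checked on the first batch, and the mirror-image ligand is used if the sense is opposite.
Assumption: (E)-but-2-en-1-ol is bought in a geometrically pure grade, because the Z isomer would give the other enantiomer.

Step 1
Reactants: 1 ethyl propionate; 2 3-(trimethylsilyl)prop-2-ynal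
Product: 4 ethyl 3-hydroxy-2-methyl-5-(trimethylsilyl)pent-4-ynoate, via lithium enolate of ethyl propionate 3 (not isolated)
Conditions: LiN(i-Pr)2, THF, −78 °C; then 2, −78 °C; aq. NH4Cl
Reagents that add atoms: none
Why: Aldol addition of a preformed lithium ester enolate to a non-enolisable ynal goes 1,2 at low temperature, and the two new centres need no control because both become sp2 in steps 2 and 3.

Step 2
Reactants: 4 ethyl 3-hydroxy-2-methyl-5-(trimethylsilyl)pent-4-ynoate
Product: 5 ethyl 2-methyl-3-oxo-5-(trimethylsilyl)pent-4-ynoate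
Conditions: Dess–Martin periodinane, CH2Cl2, 0 °C → rt
Reagents that add atoms: none
Why: Dess–Martin oxidation of a propargylic alcohol is fast and close to neutral, so the alkynylsilane and the electrophilic ynone that is formed should be left alone.

Step 3
Reactants: 5 ethyl 2-methyl-3-oxo-5-(trimethylsilyl)pent-4-ynoate
Product: 6 ethyl (2E)-3-(methoxymethoxy)-2-methyl-5-(trimethylsilyl)pent-2-en-4-ynoate
Conditions: MOMCl, i-Pr2NEt, CH2Cl2, 0 °C → rt
Reagents that add atoms: chloromethyl methyl ether, COCCl
Why: O-alkylation of the β-keto ester enolate by a hard electrophile under non-chelating amine conditions, where dipole repulsion keeps the enolate oxygen anti to the ester and the slim alkynyl group sits cis to it, should give the 2E enol ether, the only isomer that can lactonise later.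

Step 4
Reactants: 6 ethyl (2E)-3-(methoxymethoxy)-2-methyl-5-(trimethylsilyl)pent-2-en-4-ynoate
Product: 8 (2E)-3-(methoxymethoxy)-2-methylpent-2-en-4-ynoic acid, via desilylated ethyl ester 7 (not isolated)
Conditions: LiOH, THF/H2O, rt → 40 °C; then 1 M HCl to pH 4, 0 °C
Reagents that add atoms: lithium hydroxide, [Li+].[OH-]
Why: Saponification together with base-induced protiodesilylation of the alkynylsilane leaves the acetal-type MOM group untouched, and alcohol cosolvents are omitted so that no alkoxide can exchange the OMOM group by addition–elimination.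

Step 5
Reactants: 8 (2E)-3-(methoxymethoxy)-2-methylpent-2-en-4-ynoic acid
Product: 9 (5E)-5-(iodomethylidene)-4-(methoxymethoxy)-3-methylfuran-2(5H)-one
Conditions: I2, NaHCO3, MeCN, 0 °C → rt, dark
Reagents that add atoms: iodine, II
Why: In this iodo enol lactonisation the carboxylate attacks the internal carbon of the iodine-activated terminal alkyne in a 5-exo-dig mode and anti to iodine, so iodine ends trans to the ring oxygen (E), while bicarbonate and darkness limit acid- or radical-induced drift to the Z isomer.

Step 6
Reactants: 9 (5E)-5-(iodomethylidene)-4-(methoxymethoxy)-3-methylfuran-2(5H)-one; 10 (E)-but-2-en-1-ol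
Product: 11 (5E)-4-(methoxymethoxy)-3-methyl-5-[(2S)-2-methyl-4-oxobutylidene]furan-2(5H)-one
Conditions: Pd2(dba)3 (5 mol %), (S)-4-tert-butyl-2-[5-(trifluoromethyl)pyridin-2-yl]-4,5-dihydrooxazole (13 mol %), AgOSO2CF3 (1.1 equiv), 2,6-di-tert-butyl-4-methylpyridine (1.2 equiv), 10 (3 equiv), 3 Å MS, DMA, rt, dark
Reagents that add atoms: none
Why: Proposed new method: oxidative addition of the C–I bond of 9 to ligated zerovalent palladium and removal of iodide by silver triflate should give the same cationic N,N-bound alkenylpalladium that alkenyl triflates give in the known enantioselective redox-relay Heck alkenylation of acyclic alkenols, the closest known reaction type; only the iodide/silver entry and the tetronate-substituted alkenyl group are untested. Syn insertion puts the alkenyl carbon on C3 of 10 (the methyl-bearing end) and palladium on C2, β-hydride elimination and re-insertion move palladium to the carbinol carbon, and loss of the hydroxyl proton releases aldehyde 11 and zerovalent palladium, with the hindered pyridine taking up the acid so that the MOM group never meets triflic acid. No ring is closed in this step. The new stereocentre is controlled by the tert-butyl group of the oxazoline, which makes the hydroxymethyl-bearing carbon of the geometrically pure E alkenol turn away from it and so exposes one alkene face. The step needs site selectivity (bonding at the distal carbon, relay toward oxygen instead of elimination to a conjugated diene), which the C–O dipole of the allylic alcohol and the hydroxyalkylpalladium sink should secure. The palladium-bearing alkenyl carbon has no β-hydrogen next to it, so the E geometry of 9 should pass unchanged into 11.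

Step 7
Reactants: 11 (5E)-4-(methoxymethoxy)-3-methyl-5-[(2S)-2-methyl-4-oxobutylidene]furan-2(5H)-one
Product: 12 (5E)-5-[(2S)-4-hydroxy-2-methylbutylidene]-4-(methoxymethoxy)-3-methylfuran-2(5H)-one
Conditions: NaBH4, THF/MeOH, −20 °C
Reagents that add atoms: none
Why: Chemoselective borohydride reduction works because the aldehyde is far more electrophilic than the donor-substituted lactone, and the stereocentre, being β to the carbonyl, cannot enolise.

Step 8
Reactants: 12 (5E)-5-[(2S)-4-hydroxy-2-methylbutylidene]-4-(methoxymethoxy)-3-methylfuran-2(5H)-one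
Product: 13 (5E)-5-[(2S)-4-iodo-2-methylbutylidene]-4-(methoxymethoxy)-3-methylfuran-2(5H)-one
Conditions: I2, PPh3, imidazole, CH2Cl2, 0 °C, dark
Reagents that add atoms: iodine, II
Why: Appel-type iodination of a primary alcohol is quick under imidazole buffering, and a short contact time in the dark should spare the MOM group and the E alkene.

Step 9
Reactants: 14 furan-3-ylmethanol
Product: 15 3-(chloromethyl)furan
Conditions: SOCl2, pyridine, Et2O, 0 °C
Reagents that add atoms: thionyl chloride, O=S(Cl)Cl
Why: Chlorodehydroxylation with thionyl chloride works on this activated primary alcohol while pyridine traps HCl away from the acid-sensitive furan, and the labile chloride is carried on at once as a solution.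

Step 10
Reactants: 15 3-(chloromethyl)furan; 16 geranyl chloride
Product: 18 dendrolasin, via 3-furylmethylmagnesium chloride 17 (not isolated)
Conditions: Mg, THF, 0 °C (slow addition of 15); then 16, Li2CuCl4 (3 mol %), THF, 0 °C
Reagents that add atoms: none
Why: Copper-catalysed cross-coupling of a Grignard reagent with a primary allylic chloride takes place at the CH2Cl carbon (SN2 mode) with the E alkene of the geranyl unit retained, and slow Grignard formation limits homocoupling.

Step 11
Reactants: 18 dendrolasin
Product: 20 (2E,6E)-9-(furan-3-yl)-2,6-dimethylnona-2,6-dien-1-ol, via over-oxidised enal 19 (not isolated)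
Conditions: SeO2 (cat.), t-BuOOH, salicylic acid (cat.), CH2Cl2, 0 °C → rt, stopped before full conversion; then NaBH4, MeOH, 0 °C
Reagents that add atoms: tert-butyl hydroperoxide, CC(C)(C)OO
Why: The Riley allylic oxidation (ene reaction followed by [2,3]-sigmatropic shift) prefers the terminal gem-dimethyl alkene and its E methyl group, and the borohydride treatment returns the part that went on to enal 19 to the alcohol.

Step 12
Reactants: 20 (2E,6E)-9-(furan-3-yl)-2,6-dimethylnona-2,6-dien-1-ol
Product: 22 3-[(3E,7E)-9-chloro-4,8-dimethylnona-3,7-dien-1-yl]furan, via allylic mesylate 21 (not isolated)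
Conditions: MsCl, LiCl, 2,4,6-collidine, DMF, 0 °C
Reagents that add atoms: lithium chloride, [Li+].[Cl-]
Why: Mesylation followed by in situ SN2 displacement with chloride converts primary allylic alcohols into chlorides without allylic shift or loss of alkene geometry, under conditions too mild to harm the furan.

Step 13
Reactants: 13 (5E)-5-[(2S)-4-iodo-2-methylbutylidene]-4-(methoxymethoxy)-3-methylfuran-2(5H)-one; 22 3-[(3E,7E)-9-chloro-4,8-dimethylnona-3,7-dien-1-yl]furan
Product: 24 (5E)-5-[(2S,6E,10E)-13-(furan-3-yl)-2,6,10-trimethyltrideca-6,10-dien-1-ylidene]-4-(methoxymethoxy)-3-methylfuran-2(5H)-one, via alkylzinc iodide 23 (not isolated)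
Conditions: activated Zn dust, LiCl, THF, 25–35 °C, dark; then 22 (1.2 equiv), CoBr2 (10 mol %), THF/NMP, −10 °C
Reagents that add atoms: none
Why: LiCl-promoted zinc insertion into a primary iodide tolerates the lactone, and the cobalt-catalysed allylation of alkylzinc reagents is a known coupling that attacks the CH2Cl carbon (SN2) and keeps the allyl geometry, whereas copper catalysis would give the SN2′ product.

Step 14
Reactants: 24 (5E)-5-[(2S,6E,10E)-13-(furan-3-yl)-2,6,10-trimethyltrideca-6,10-dien-1-ylidene]-4-(methoxymethoxy)-3-methylfuran-2(5H)-one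
Product: 26 (5E)-5-[(2S,6E,10E)-13-(furan-3-yl)-2,6,10-trimethyltrideca-6,10-dien-1-ylidene]-4-hydroxy-3-methylfuran-2(5H)-one, via trimethylsilyl tetronate 25 (not isolated)
Conditions: Me3SiOTf (2 equiv), 2,2′-bipyridyl (3 equiv), CH2Cl2, 0 °C, dark; then H2O; crude product used at once
Reagents that add atoms: none
Why: In this silyl triflate–bipyridyl acetal cleavage the good tetronate leaving group departs as its silyl ether and the MeOCH2 unit is held as a pyridinium salt until water is added, so neither free Brønsted acid nor a free oxocarbenium ion reaches the furan, the trisubstituted alkenes or the E-ylidene unit.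

Step 15
Reactants: 26 (5E)-5-[(2S,6E,10E)-13-(furan-3-yl)-2,6,10-trimethyltrideca-6,10-dien-1-ylidene]-4-hydroxy-3-methylfuran-2(5H)-one; 27 stearoyl chloride
Product: 28 (2E)-2-[(2S,6E,10E)-13-(furan-3-yl)-2,6,10-trimethyltrideca-6,10-dien-1-ylidene]-4-methyl-5-oxo-2,5-dihydrofuran-3-yl octadecanoate (target)
Conditions: 27 (1.1 equiv), i-Pr2NEt (1.3 equiv), CH2Cl2, −20 → 0 °C, dark
Reagents that add atoms: none
Why: O-acylation of the tetronate anion at O4 is the expected course because C3 is blocked by methyl, and a hindered amine in place of a nucleophilic catalyst avoids conjugate addition–elimination at the ylidene carbon and deprotonation at the allylic stereocentre.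

Compound list
1 | ethyl propionate | CCC(=O)OCC | starting material
2 | 3-(trimethylsilyl)prop-2-ynal | C[Si](C)(C)C#CC=O | starting material
3 | lithium enolate of ethyl propionate (kinetic geometry, of no consequence) | C/C=C(\OCC)O[Li] | intermediate
4 | ethyl 3-hydroxy-2-methyl-5-(trimethylsilyl)pent-4-ynoate (mixture of racemic diastereomers) | CCOC(=O)C(C)C(O)C#C[Si](C)(C)C | intermediate
5 | ethyl 2-methyl-3-oxo-5-(trimethylsilyl)pent-4-ynoate (racemic, enolisable) | CCOC(=O)C(C)C(=O)C#C[Si](C)(C)C | intermediate
6 | ethyl (2E)-3-(methoxymethoxy)-2-methyl-5-(trimethylsilyl)pent-2-en-4-ynoate (ester cis to alkynyl) | C[Si](C)(C)C#C/C(OCOC)=C(/C)C(=O)OCC | intermediate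
7 | ethyl (2E)-3-(methoxymethoxy)-2-methylpent-2-en-4-ynoate | C#C/C(OCOC)=C(/C)C(=O)OCC | intermediate
8 | (2E)-3-(methoxymethoxy)-2-methylpent-2-en-4-ynoic acid (CO2H cis to ethynyl) | C#C/C(OCOC)=C(/C)C(=O)O | intermediate
9 | (5E)-5-(iodomethylidene)-4-(methoxymethoxy)-3-methylfuran-2(5H)-one (I trans to ring O) | COCOC1=C(C)C(=O)O/C1=C/I | intermediate
10 | (E)-but-2-en-1-ol | C/C=C/CO | starting material
11 | (5E)-4-(methoxymethoxy)-3-methyl-5-[(2S)-2-methyl-4-oxobutylidene]furan-2(5H)-one | COCOC1=C(C)C(=O)O/C1=C/[C@@H](C)CC=O | intermediate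
12 | (5E)-5-[(2S)-4-hydroxy-2-methylbutylidene]-4-(methoxymethoxy)-3-methylfuran-2(5H)-one | COCOC1=C(C)C(=O)O/C1=C/[C@@H](C)CCO | intermediate
13 | (5E)-5-[(2S)-4-iodo-2-methylbutylidene]-4-(methoxymethoxy)-3-methylfuran-2(5H)-one | COCOC1=C(C)C(=O)O/C1=C/[C@@H](C)CCI | intermediate
14 | furan-3-ylmethanol | OCc1ccoc1 | starting material
15 | 3-(chloromethyl)furan | ClCc1ccoc1 | intermediate
16 | geranyl chloride, (2E)-1-chloro-3,7-dimethylocta-2,6-diene | CC(C)=CCC/C(C)=C/CCl | starting material
17 | (furan-3-ylmethyl)magnesium chloride | Cl[Mg]Cc1ccoc1 | intermediate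
18 | dendrolasin, 3-[(3E)-4,8-dimethylnona-3,7-dien-1-yl]furan | CC(C)=CCC/C(C)=C/CCc1ccoc1 | intermediate
19 | (2E,6E)-9-(furan-3-yl)-2,6-dimethylnona-2,6-dienal | O=C/C(C)=C/CC/C(C)=C/CCc1ccoc1 | intermediate
20 | (2E,6E)-9-(furan-3-yl)-2,6-dimethylnona-2,6-dien-1-ol | OC/C(C)=C/CC/C(C)=C/CCc1ccoc1 | intermediate
21 | (2E,6E)-9-(furan-3-yl)-2,6-dimethylnona-2,6-dien-1-yl methanesulfonate | CS(=O)(=O)OC/C(C)=C/CC/C(C)=C/CCc1ccoc1 | intermediate
22 | 3-[(3E,7E)-9-chloro-4,8-dimethylnona-3,7-dien-1-yl]furan | ClC/C(C)=C/CC/C(C)=C/CCc1ccoc1 | intermediate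
23 | {(3S,4E)-4-[3-(methoxymethoxy)-4-methyl-5-oxofuran-2(5H)-ylidene]-3-methylbutyl}zinc iodide | COCOC1=C(C)C(=O)O/C1=C/[C@@H](C)CC[Zn]I | intermediate
24 | (5E)-5-[(2S,6E,10E)-13-(furan-3-yl)-2,6,10-trimethyltrideca-6,10-dien-1-ylidene]-4-(methoxymethoxy)-3-methylfuran-2(5H)-one | COCOC1=C(C)C(=O)O/C1=C/[C@@H](C)CCC/C(C)=C/CC/C(C)=C/CCc1ccoc1 | intermediate
25 | 4-O-trimethylsilyl analogue of 24 | C[Si](C)(C)OC1=C(C)C(=O)O/C1=C/[C@@H](C)CCC/C(C)=C/CC/C(C)=C/CCc1ccoc1 | intermediate
26 | (5E)-5-[(2S,6E,10E)-13-(furan-3-yl)-2,6,10-trimethyltrideca-6,10-dien-1-ylidene]-4-hydroxy-3-methylfuran-2(5H)-one | OC1=C(C)C(=O)O/C1=C/[C@@H](C)CCC/C(C)=C/CC/C(C)=C/CCc1ccoc1 | intermediate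
27 | stearoyl chloride (octadecanoyl chloride) | CCCCCCCCCCCCCCCCCC(=O)Cl | starting material
28 | (2E)-2-[(2S,6E,10E)-13-(furan-3-yl)-2,6,10-trimethyltrideca-6,10-dien-1-ylidene]-4-methyl-5-oxo-2,5-dihydrofuran-3-yl octadecanoate | CCCCCCCCCCCCCCCCCC(=O)OC1=C(C)C(=O)O/C1=C/[C@@H](C)CCC/C(C)=C/CC/C(C)=C/CCc1ccoc1 | target

Total step count: 15. Longest linear sequence: 11 steps (steps 1–8, 13, 14, 15).

Steps most likely to fail

**Step 6.** The alkenylpalladium is crowded by the cis C4–OMOM group and can chelate through it, so it may insert slowly. Alkenol isomerisation, elimination toward a conjugated diene, poor facial selectivity or hydride-induced E-to-Z drift could then take over.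

The fallback sets out from 9 and returns at 12, and it buys the stereocentre instead of creating it.
- (R)-butane-1,3-diol F1 is silylated at the primary hydroxyl (t-BuMe2SiCl, imidazole) to (R)-4-(tert-butyldimethylsilyloxy)butan-2-ol F2.
- Appel iodination with inversion gives (S)-tert-butyl(3-iodobutoxy)dimethylsilane F3.
- Iodine–lithium exchange with t-BuLi in pentane/Et2O at −100 °C gives, with retention, (S)-[4-(tert-butyldimethylsilyloxy)butan-2-yl]lithium F4.
- Me3SiCH2ZnBr·LiBr converts F4 into the configurationally stable mixed dialkylzinc F5.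
- A stereoretentive Negishi coupling of this secondary alkylzinc with 9, catalysed by dichloro[1,3-bis(2,6-di(pentan-3-yl)phenyl)imidazol-2-ylidene](3-chloropyridine)palladium at −25 °C → rt, should give the tert-butyldimethylsilyl ether of 12 F6. Both the sp3 configuration and the E alkene should be kept.
- HF·pyridine in THF then releases 12.

**Step 5.** Iodine may attack the electron-rich enol-ether carbon next to the carboxylate with loss of CO2. Closure may go 6-endo, or excess iodine may equilibrate the E iodide.

The fallback sets out from 4 and returns at 9. It lactonises before the enol ether exists.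
- LiOH in THF/H2O turns 4 into 3-hydroxy-2-methylpent-4-ynoic acid F7.
- I2/NaHCO3 in MeCN closes this simple 4-pentynoic acid type by the well-established 5-exo-dig anti iodolactonisation to (5E)-4-hydroxy-5-(iodomethylidene)-3-methyloxolan-2-one F8.
- Dess–Martin oxidation of the secondary alcohol, followed by spontaneous enolisation, gives (5E)-4-hydroxy-5-(iodomethylidene)-3-methylfuran-2(5H)-one F9.
- MOMCl with i-Pr2NEt at 0 °C in the dark gives 9.
- This path also removes the enol-ether geometry question of step 3 and the slow saponification of step 4.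

**Step 13.** Transfer of the alkyl group from the rather unreactive alkylzinc iodide to cobalt may be sluggish. That would allow homocoupling, leakage to the SN2′ isomer or isomerisation of the ylidene alkene by low-valent cobalt.

The fallback sets out from 13 and 20 and returns at 24, and it uses no preformed organometallic.
- Alcohol 20 is acetylated (Ac2O, pyridine) to (2E,6E)-9-(furan-3-yl)-2,6-dimethylnona-2,6-dien-1-yl acetate F10.
- F10 is joined to iodide 13 by nickel-catalysed reductive cross-electrophile allylation (NiCl2·dme, 4,4′,4″-tri-tert-butyl-2,2′:6′,2″-terpyridine, Zn dust, THF/DMA, rt).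
- In that reaction the alkyl radical from 13 is captured at the unsubstituted CH2 end of the allylnickel intermediate, whose syn form leads to the E alkene.

Further compounds
F1 | step 6 | (R)-butane-1,3-diol | C[C@@H](O)CCO
F2 | step 6 | (R)-4-(tert-butyldimethylsilyloxy)butan-2-ol | C[C@@H](O)CCO[Si](C)(C)C(C)(C)C
F3 | step 6 | (S)-tert-butyl(3-iodobutoxy)dimethylsilane | C[C@H](I)CCO[Si](C)(C)C(C)(C)C
F4 | step 6 | (S)-[4-(tert-butyldimethylsilyloxy)butan-2-yl]lithium | C[C@H]([Li])CCO[Si](C)(C)C(C)(C)C
F5 | step 6 | (S)-[4-(tert-butyldimethylsilyloxy)butan-2-yl](trimethylsilylmethyl)zinc | C[C@H]([Zn]C[Si](C)(C)C)CCO[Si](C)(C)C(C)(C)C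
F6 | step 6 | tert-butyldimethylsilyl ether of 12 | COCOC1=C(C)C(=O)O/C1=C/[C@@H](C)CCO[Si](C)(C)C(C)(C)C
F7 | step 5 | 3-hydroxy-2-methylpent-4-ynoic acid (mixture of racemic diastereomers) | C#CC(O)C(C)C(=O)O
F8 | step 5 | (5E)-4-hydroxy-5-(iodomethylidene)-3-methyloxolan-2-one (mixture of racemic diastereomers) | CC1C(=O)O/C(=C/I)C1O
F9 | step 5 | (5E)-4-hydroxy-5-(iodomethylidene)-3-methylfuran-2(5H)-one | OC1=C(C)C(=O)O/C1=C/I
F10 | step 13 | (2E,6E)-9-(furan-3-yl)-2,6-dimethylnona-2,6-dien-1-yl acetate | CC(=O)OC/C(C)=C/CC/C(C)=C/CCc1ccoc1
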